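All runs stem from a simulated flask with made-up constants; noise was put on by code.

Count each charge in equivalents of partner to substrate, and reckon with the share of substrate still left, not the target made.

| flask | substrate | partner | gas | remark | time |
|---|---|---|---|---|---|
| violet | 0.24 M | 0.37 M | 74 mM (held) | run made earlier |  |
| teal | 0.24 M | 0.58 M | 74 mM (held) | run made earlier |  |
| flask | 0.24 M | 0.264 M | 74 mM (held) |  | 1.5 h |

| violet: time / min | violet: target / % | teal: time / min | teal: target / % |
|---|---|---|---|
| 25.0 | 93 | 8.00 | 64 |
| 50.0 | 94 | 20.0 | 90 |
| 80.0 | 93 | 50.0 | 98 |
| 120 | 91 | 120 | 102 |

(each reading ± 1.5 percentage points)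

* amount of target at 1.5 h, in percent of the substrate charged
* the change that raises the amount of target at 1.5 h, in percent of the substrate charged most ("none" if none brings more than 2 percentage points) (alpha / eta / delta / none)
* amount of target at 1.5 h, in percent of the substrate charged, after eta

- alpha: doubling the amount of partner, all else as stated
- eta: doubling the transfer coefficient of the gas, all else as stated
- delta: doubling the saturation concentration of gas, all else as stated

- at the start none of the gas is in solution

Read teal down its column: the share not yet target falls to 36.0 % at 8.00 min and 10.0 % at 20.0 min. That is a roughly pseudo-first-order fall with a half-time near 6.02 min. At that pace 90 min is far longer, so expect little from more time or from eta.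

Now read violet against teal. Violet sits 7.25 % short of full on average, while teal climbs to about full, so tie the shortfall to partner.

My own guess is that substrate is lost in proportion to [target]/[partner] as it reacts. With r the equivalents, summing over the share left gives a weight r·ln(r/(r−1))−1. Violet weighs 0.613 and teal 0.291, which puts teal's loss at 3.44 %. Its late readings are 98 % and 102 %, so that reckoned loss sits on the high side.

The flask weighs 1.64, more than violet. Its lost share, violet's shortfall scaled by the two weights, is 19.4 %. I commit to 80.6 % target, the same after eta, and choose alpha.

The forecast stands higher: 87 % (79 % to 92 %), best alpha, 88 % after eta, since “trapping weakens late in the run”.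

The flask gives 80.2 % target, and 80.1 % after eta; alpha is best, adding 17 percentage points.

    substrate + partner → intermediate (k = 5.72 M⁻¹ min⁻¹)
    second reagent + intermediate → target (k = 1.90 M⁻¹ min⁻¹)
    gas ⇌ second reagent, rate k3*(csat - [second reagent]) (kL = 29.6 min⁻¹)
    substrate + target → side product (k = 3.76 M⁻¹ min⁻¹)

So the flask falls short by 19.8 % against the reckoned lost share of 19.4 %, and its target still stands at 80.2 % after 15.0 h. Take the neighbouring flask with 0.45 M of partner, 1.88 equiv: its weight is 0.429, so its lost share reckons to 5.08 %. It gives 95.9 % target, with 4.09 % as side product.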